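**Retrosynthetic overview**
- Target (the 15-O-acetate of the A-type prostaglandin of the 1-series) ⇐ acid-mediated desilylation–dehydration (forms C10=C11) of an 11-O-silyl-15-O-acetyl E-type ketone; the C11 oxygen is a sacrificial control element.
- C12–C13 (sets C12 and, through protonation, C8) ⇐ visible-light nickel-catalysed reductive conjugate alkenylation of a 2-(6-carboxyhexyl)-4-silyloxycyclopentenone with an (E)-alkenyl iodide that already carries the C15 acetate.
- C7–C8 ⇐ B-alkyl Suzuki–Miyaura coupling of (R)-4-silyloxy-2-iodocyclopentenone with hept-6-enoic acid/9-BBN; the iodoenone ⇐ α-iodination of (R)-4-(tert-butyldimethylsilyloxy)cyclopent-2-enone.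
- Alkenyl iodide ⇐ (S)-oct-1-yn-3-ol by hydrozirconation–iodination, then acetylation.
- Rings: the only ring, the cyclopentenone, is bought intact; no ring is formed in the route.

Assumption: the target is the 15-O-acetylated A-type prostaglandin of the 1-series with the 8R,12S,15S configuration read from the SMILES, and (R)-4-(tert-butyldimethylsilyloxy)cyclopent-2-en-1-one and (S)-oct-1-yn-3-ol are taken as purchasable enantiopure building blocks.

**Route**

Step 1
Reactants: 1 (4R)-4-(tert-butyldimethylsilyloxy)cyclopent-2-en-1-one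
Product: 2 (4R)-4-(tert-butyldimethylsilyloxy)-2-iodocyclopent-2-en-1-one
Conditions: I2 (1.5 equiv), pyridine–CH2Cl2 (1:1), 0 °C → rt
Reagents that add atoms: iodine, II
Why: Pyridine-mediated α-iodination of an enone (conjugate addition of pyridine, iodination of the enolate, then β-elimination of pyridine from the re-formed enolate), which does not touch the C4 stereocentre.

Step 2
Reactants: 2 (4R)-4-(tert-butyldimethylsilyloxy)-2-iodocyclopent-2-en-1-one; 3 hept-6-enoic acid
Product: 5 (4R)-2-(6-carboxyhexyl)-4-(tert-butyldimethylsilyloxy)cyclopent-2-en-1-one, via alkylborane 4 (not isolated)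
Conditions: 3 (1.3 equiv), 9-BBN-H (2.1 equiv per 3), THF, 0 °C → rt; then 2, PdCl2(dppf) (3 mol %), Ph3As (3 mol %), Cs2CO3 (3 equiv), DMF–THF–H2O, rt; work-up at pH 4
Reagents that add atoms: none
Why: B-alkyl Suzuki–Miyaura coupling, in which one equivalent of 9-BBN-H is consumed by the carboxylic acid as an acyloxyborane, the second hydroborates the terminal alkene anti-Markovnikov, and the alkylborane couples with the reactive α-iodoenone at room temperature without disturbing the γ-silyloxy stereocentre.

Step 3
Reactants: 6 (S)-oct-1-yn-3-ol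
Product: 8 (1E,3S)-1-iodooct-1-en-3-ol, via alkenylzirconocene 7 (not isolated)
Conditions: Cp2Zr(H)Cl (2.2 equiv), THF, rt, dark; then I2 (1.1 equiv), 0 °C; 0.5 M HCl work-up
Reagents that add atoms: iodine, II
Why: Hydrozirconation–iodinolysis, in which the first equivalent of Cp2Zr(H)Cl forms the zirconium alkoxide, the second adds syn across the alkyne with zirconium at the terminal carbon, and iodine cleaves the C–Zr bond with retention to give only the E iodide, leaving the carbinol centre untouched.

Step 4
Reactants: 8 (1E,3S)-1-iodooct-1-en-3-ol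
Product: 9 (1E,3S)-1-iodooct-1-en-3-yl acetate
Conditions: Ac2O (1.5 equiv), pyridine, DMAP (5 mol %), CH2Cl2, 0 °C → rt
Reagents that add atoms: acetic anhydride, CC(=O)OC(C)=O
Why: DMAP-catalysed O-acylation of a secondary alcohol, which installs the C15 acetate of the target without affecting configuration or the alkenyl iodide.

Step 5
Reactants: 5 (4R)-2-(6-carboxyhexyl)-4-(tert-butyldimethylsilyloxy)cyclopent-2-en-1-one; 9 (1E,3S)-1-iodooct-1-en-3-yl acetate
Product: 12 ketone 7-[(1R,2R,3R)-2-[(1E,3S)-3-acetoxyoct-1-en-1-yl]-3-(tert-butyldimethylsilyloxy)-5-oxocyclopentyl]heptanoic acid, via silyl ester 10 (not isolated), via silyl enol ether 11 (not isolated)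
Conditions: 5 (1.0 equiv), 9 (1.3 equiv), NiBr2(dme) (10 mol %), 4,4'-di-tert-butyl-2,2'-bipyridine (12 mol %), 4CzIPN (2 mol %), Hantzsch ester (1.5 equiv), Et3SiCl (2.5 equiv), 2,6-lutidine (3.5 equiv), DMA, 450 nm LEDs, 20 °C; then AcOH–THF–H2O (1:3:1), 0 °C
Reagents that add atoms: chlorotriethylsilane, CC[Si](Cl)(CC)CC (its silyl groups sit only in 10 and 11 and are lost on work-up)
Why: Proposed new method: a visible-light-driven nickel-catalysed reductive conjugate alkenylation, in which 4CzIPN excited at 450 nm is quenched by the Hantzsch ester and its radical anion reduces divalent nickel to zerovalent nickel, which with Et3SiCl converts enone 10 into a 1-silyloxyallyl nickel chloride on the ring face anti to the C11 silyl ether; a second photochemical one-electron reduction gives the monovalent allylnickel, which inserts into the C–I bond of 9 with retention of the E geometry and reductively eliminates to forge C12–C13 trans to the silyloxy group as silyl enol ether 11, and protonation on work-up places the C8 chain trans to C12 (the thermodynamic arrangement, equilibrated again in step 6); the closest known reactions are the manganese-driven nickel-catalysed reductive conjugate addition of aryl and alkenyl halides to enones with chlorosilanes and nickel/photoredox cross-electrophile coupling.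

Step 6
Reactants: 12 ketone 7-[(1R,2R,3R)-2-[(1E,3S)-3-acetoxyoct-1-en-1-yl]-3-(tert-butyldimethylsilyloxy)-5-oxocyclopentyl]heptanoic acid
Product: 14 enone 7-[(1R,2S)-2-[(1E,3S)-3-acetoxyoct-1-en-1-yl]-5-oxocyclopent-3-en-1-yl]heptanoic acid (the target), via hydroxy ketone 13 (not isolated)
Conditions: AcOH–H2O (9:1), 60 °C, 20 h
Reagents that add atoms: none
Why: Acid-mediated cleavage of the silyl ether followed by acid-catalysed β-elimination of the β-hydroxy ketone through its enol (the classical dehydration of an E-type to an A-type prostaglandin), during which C8 equilibrates to the more stable trans arrangement while C12 and the C15 acetate are untouched in the weakly acidic, acetic-acid-rich medium.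

**Compound list**

1 | (4R)-4-(tert-butyldimethylsilyloxy)cyclopent-2-en-1-one | O=C1C=C[C@H](O[Si](C)(C)C(C)(C)C)C1 | starting material
2 | (4R)-4-(tert-butyldimethylsilyloxy)-2-iodocyclopent-2-en-1-one | O=C1C(I)=C[C@H](O[Si](C)(C)C(C)(C)C)C1 | intermediate
3 | hept-6-enoic acid | C=CCCCCC(=O)O | starting material
4 | 9-borabicyclo[3.3.1]nonan-9-yl 7-(9-borabicyclo[3.3.1]nonan-9-yl)heptanoate | O=C(CCCCCCB1C2CCCC1CCC2)OB1C2CCCC1CCC2 | intermediate (not isolated)
5 | (4R)-2-(6-carboxyhexyl)-4-(tert-butyldimethylsilyloxy)cyclopent-2-en-1-one | O=C1C(CCCCCCC(=O)O)=C[C@H](O[Si](C)(C)C(C)(C)C)C1 | intermediate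
6 | (S)-oct-1-yn-3-ol | CCCCC[C@@H](C#C)O | starting material
7 | [(1E,3S)-3-[chlorobis(cyclopentadienyl)zirconiooxy]oct-1-en-1-yl]chlorobis(cyclopentadienyl)zirconium (cyclopentadienyl rings drawn σ-bonded) | CCCCC[C@@H](/C=C/[Zr](Cl)(C1C=CC=C1)C1C=CC=C1)O[Zr](Cl)(C1C=CC=C1)C1C=CC=C1 | intermediate (not isolated)
8 | (1E,3S)-1-iodooct-1-en-3-ol | CCCCC[C@@H](/C=C/I)O | intermediate
9 | (1E,3S)-1-iodooct-1-en-3-yl acetate | CCCCC[C@@H](/C=C/I)OC(C)=O | intermediate
10 | triethylsilyl 7-[(3R)-3-(tert-butyldimethylsilyloxy)-5-oxocyclopent-1-en-1-yl]heptanoate | O=C1C(CCCCCCC(=O)O[Si](CC)(CC)CC)=C[C@H](O[Si](C)(C)C(C)(C)C)C1 | intermediate (not isolated)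
11 | triethylsilyl 7-[(4R,5R)-5-[(1E,3S)-3-acetoxyoct-1-en-1-yl]-4-(tert-butyldimethylsilyloxy)-2-(triethylsilyloxy)cyclopent-1-en-1-yl]heptanoate | CCCCC[C@@H](/C=C/[C@H]1[C@H](O[Si](C)(C)C(C)(C)C)CC(O[Si](CC)(CC)CC)=C1CCCCCCC(=O)O[Si](CC)(CC)CC)OC(C)=O | intermediate (not isolated)
12 | 7-[(1R,2R,3R)-2-[(1E,3S)-3-acetoxyoct-1-en-1-yl]-3-(tert-butyldimethylsilyloxy)-5-oxocyclopentyl]heptanoic acid (the 11-O-silyl-15-O-acetyl E-type prostaglandin of the 1-series) | CCCCC[C@@H](/C=C/[C@H]1[C@H](O[Si](C)(C)C(C)(C)C)CC(=O)[C@@H]1CCCCCCC(=O)O)OC(C)=O | intermediate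
13 | 7-[(1R,2R,3R)-2-[(1E,3S)-3-acetoxyoct-1-en-1-yl]-3-hydroxy-5-oxocyclopentyl]heptanoic acid (the 15-O-acetyl E-type prostaglandin of the 1-series) | CCCCC[C@@H](/C=C/[C@H]1[C@H](O)CC(=O)[C@@H]1CCCCCCC(=O)O)OC(C)=O | intermediate (not isolated)
14 | 7-[(1R,2S)-2-[(1E,3S)-3-acetoxyoct-1-en-1-yl]-5-oxocyclopent-3-en-1-yl]heptanoic acid (the 15-O-acetyl A-type prostaglandin of the 1-series, CNP0281518.1) | CCCCC[C@@H](/C=C/[C@H]1C=CC(=O)[C@@H]1CCCCCCC(=O)O)OC(C)=O | target

**Step count and risks**

Total steps: 6. Longest linear sequence: 4 steps (1 → 2 → 5 → 12 → 14; the side-chain branch 6 → 8 → 9 → 12 → 14 is also 4).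

Most likely to fail, in order:

- **Step 5 (the proposed new step).** Low-valent nickel may ionise the allylic acetate of 9 or of the product, homocouple 9, or simply reduce the enone; the anti selectivity and the photochemical turnover are untested on this substrate. The fallback uses known chemistry and sets out from 6 and 5. Alcohol 6 is acetylated (Ac2O, pyridine, DMAP) to (S)-oct-1-yn-3-yl acetate F1. F1 is hydroborated with pinacolborane (10 mol % dicyclohexylborane, neat, rt) to the alkenylboronate (1E,3S)-1-(4,4,5,5-tetramethyl-1,3,2-dioxaborolan-2-yl)oct-1-en-3-yl acetate F2. F2 is then added to enone 5 with [Rh(cod)OH]2 (3 mol %) and KHCO3 (1 equiv) in dioxane–H2O at 30 °C, a rhodium-catalysed 1,4-addition of an alkenylboron reagent that enters anti to the C11 silyl ether. This comes back to the route at 12.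

- **Step 2.** The free carboxylic acid may give incomplete hydroboration or slow reduction of the acyloxyborane, and the 4-silyloxy-iodoenone is base-sensitive. The fallback sets out from 2 and swaps 3 for purchased methyl hept-6-enoate (C=CCCCCC(=O)OC). Hydroboration with 9-BBN-H (1.05 equiv) gives methyl 7-(9-borabicyclo[3.3.1]nonan-9-yl)heptanoate F3, used in solution. Coupling with 2 under the same PdCl2(dppf)/Ph3As/Cs2CO3 conditions gives methyl 7-[(3R)-3-(tert-butyldimethylsilyloxy)-5-oxocyclopent-1-en-1-yl]heptanoate F4. The ester is then cleaved under near-neutral conditions with Me3SnOH (1,2-dichloroethane, 70 °C), coming back to the route at 5.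

- **Step 6.** Dehydration may stall at 13, or long heating in acid may erode the allylic acetate. The fallback sets out from 12 and switches from acid solvolysis to a base-induced β-elimination through the enolate: DBU (2.5 equiv), CH2Cl2, 0 °C, which expels the silanolate directly from the C10 enolate without passing through 13. It is quenched early with pH 4 buffer to avoid base isomerisation of the enone into the ring-conjugated B-type dienone, and comes back to the route at 14. It makes no new compound.

Further compounds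
F1 | step 5 | (S)-oct-1-yn-3-yl acetate | CCCCC[C@@H](C#C)OC(C)=O
F2 | step 5 | (1E,3S)-1-(4,4,5,5-tetramethyl-1,3,2-dioxaborolan-2-yl)oct-1-en-3-yl acetate | CCCCC[C@@H](/C=C/B1OC(C)(C)C(C)(C)O1)OC(C)=O
F3 | step 2 | methyl 7-(9-borabicyclo[3.3.1]nonan-9-yl)heptanoate | COC(=O)CCCCCCB1C2CCCC1CCC2
F4 | step 2 | methyl 7-[(3R)-3-(tert-butyldimethylsilyloxy)-5-oxocyclopent-1-en-1-yl]heptanoate | COC(=O)CCCCCCC1=C[C@H](O[Si](C)(C)C(C)(C)C)CC1=O
F0 | step 6 | none | none
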